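Both lactone rings (ring A, bearing the 4-aryloxy-3-methoxybenzyl group, and ring B) are disconnected at O-1–C-5 and C-2–C-3: the O-1–C-2(=O) unit is a CO2 equivalent spanning C-5 and C-3, which are 1,3-related through the C-4 stereocentre, and C-3 is the β-carbon of a styrene formed with the adjacent benzylic CH2 and its arene. A bis-(E)-styrene carrying an (S)-configured CH2Cl arm on each allylic carbon therefore takes up formate-derived CO2 radical anion at C-3, the carboxylates displace chloride, and base equilibration sets the trans (3S,4S) lactones, all in one pot. The precursor comes from a copper-catalysed asymmetric allylic alkylation, cross-metathesis and a double Suzuki coupling onto a dibromo diaryl ether.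

Key step: step 7

Remark: lactone numbering is O-1, C-2 (C=O), C-3 (α-CH), C-4 (β-CH), C-5 (OCH2). Both lactones of the target are (3S,4S), the mirror image of common natural (3R,4R)-arctigenin, so both halves are built from one (S)-fragment.

Assumption: in step 1 the (S,S,S)-phosphoramidite is taken to deliver (S)-4; the sense of induction would be confirmed on the first run, and the (R,R,R)-ligand used instead should it prove opposite.

Step 1
Reactants: 1 3,4-dimethoxybenzyl chloride; 2 (E)-1,4-dichlorobut-2-ene
Product: 4 (S)-4-[2-(chloromethyl)but-3-en-1-yl]-1,2-dimethoxybenzene, via 3,4-dimethoxybenzylmagnesium chloride 3 (not isolated)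
Conditions: Mg, Et2O, 0 °C (slow addition); then 2, CuTC (copper thiophene-2-carboxylate, CuO2CC4H3S, 3 mol%), (S,S,S)-phosphoramidite from (S)-BINOL and bis[(S)-1-phenylethyl]amine (3.3 mol%), CH2Cl2, −78 °C
Reagents that add atoms: none
Why: Copper-catalysed asymmetric allylic alkylation (SN2') of the symmetrical dichloride by the benzylic Grignard reagent should give the branched homoallyl chloride, the chiral copper–phosphoramidite complex choosing the enantiotopic alkene face and so setting the (S) centre that becomes C-4 of both lactones; the remaining chloride is no longer allylic and should not react again.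

Step 2
Reactants: 4 (S)-homoallyl chloride; 5 vinylboronic acid pinacol ester
Product: 6 2-[(1E,3S)-3-(chloromethyl)-4-(3,4-dimethoxyphenyl)but-1-en-1-yl]-4,4,5,5-tetramethyl-1,3,2-dioxaborolane
Conditions: second-generation Hoveyda–Grubbs catalyst [RuCl2(H2IMes)(=CH-C6H4-2-OiPr)] (5 mol%), 5 (3 equiv), CH2Cl2, 40 °C
Reagents that add atoms: none
Why: Olefin cross-metathesis with the vinyl boronate, which homodimerises only slowly, should give the (E)-alkenyl boronate with loss of ethene and without touching the allylic stereocentre.

Step 3
Reactants: 7 5-bromo-2-hydroxy-3-methoxybenzaldehyde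
Product: 8 2-(benzyloxy)-5-bromo-3-methoxybenzaldehyde
Conditions: BnBr, K2CO3, DMF, 50 °C
Reagents that add atoms: benzyl bromide, BrCc1ccccc1
Why: Williamson etherification of the phenoxide should protect the oxygen that becomes the free phenol of the target.

Step 4
Reactants: 8 2-(benzyloxy)-5-bromo-3-methoxybenzaldehyde
Product: 10 2-(benzyloxy)-5-bromo-3-methoxyphenol, via aryl formate 9 (not isolated)
Conditions: mCPBA, CH2Cl2, rt; then K2CO3 (cat.), MeOH, rt
Reagents that add atoms: mCPBA (3-chloroperoxybenzoic acid), OOC(=O)c1cccc(Cl)c1
Why: Baeyer–Villiger (Dakin-type) oxidation should proceed with migration of the electron-rich ortho-alkoxy aryl group to give the aryl formate, which methanolysis cleaves to the phenol with the substitution pattern of the central ring fixed unambiguously.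

Step 5
Reactants: 10 2-(benzyloxy)-5-bromo-3-methoxyphenol; 11 4-bromo-1-iodo-2-methoxybenzene
Product: 12 2-(benzyloxy)-5-bromo-1-(4-bromo-2-methoxyphenoxy)-3-methoxybenzene
Conditions: CuI (10 mol%), picolinic acid (20 mol%), K3PO4, DMSO, 80 °C, argon
Reagents that add atoms: none
Why: Ullmann-type C–O coupling under copper iodide/picolinic acid catalysis tolerates ortho substituents on both partners and should take place at the C–I bond in preference to either C–Br bond.

Step 6
Reactants: 12 dibromo diaryl ether; 6 (S,E)-alkenyl boronate (2.3 equiv)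
Product: 13 2-(benzyloxy)-5-[(1E,3S)-3-(chloromethyl)-4-(3,4-dimethoxyphenyl)but-1-en-1-yl]-1-{4-[(1E,3S)-3-(chloromethyl)-4-(3,4-dimethoxyphenyl)but-1-en-1-yl]-2-methoxyphenoxy}-3-methoxybenzene
Conditions: PdCl2(dppf) (5 mol%), K3PO4, dioxane/H2O, 80 °C
Reagents that add atoms: none
Why: Double Suzuki–Miyaura coupling should join both aryl bromides to the alkenyl boronate with retention of the (E) geometry, the primary alkyl chlorides being inert to this palladium catalyst and to the mild base.

Step 7
Reactants: 13 bis-(E)-styrene dichloride
Product: 16 O-benzyl ether of the target with both lactones (3S,4S)-trans, via dipotassium bis-chlorocarboxylate 14 (not isolated), via C-3 epimeric bis-lactone mixture 15 (not isolated)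
Conditions: HCO2K (8 equiv), 4DPAIPN (2 mol%), 2,4,6-triisopropylbenzenethiol (20 mol%), DMSO, 450 nm LEDs, rt; then 70 °C; then DBU, 70 °C
Reagents that add atoms: potassium formate, [K+].[O-]C=O
Why: A thiyl radical formed on photo-initiation abstracts hydrogen from formate, and the CO2 radical anion adds to the alkene carbon remote from the arene (future C-3 of each lactone) to form the C-2–C-3 bond and a benzylic radical, which takes hydrogen back from the thiol and carries the chain. On warming, each γ-chloro carboxylate closes by 5-exo-tet SN2 attack of a carboxylate oxygen on its CH2Cl carbon (O-1–C-5 bond), so that the whole O–C(=O) unit of both lactone rings comes from formate. The closest known reaction type is the photochemical, thiol-catalysed anti-Markovnikov hydrocarboxylation of styrenes with formate salts, joined to the classical lactonisation of γ-halo carboxylates. The C-4 centres are carried unchanged from 6, and the C-3 centres, formed without useful control in the radical addition, are set by DBU equilibration through the lactone enolates to the more stable trans arrangement, which is (3S,4S) in both rings. The step needs regioselectivity for C-3 (secured by the benzylic stabilisation of the adduct radical), survival of the C–Cl bonds during the radical stage (a primary alkyl chloride lies beyond the reducing power of the CO2 radical anion, and the hindered thiolate and formate are poor nucleophiles towards the β-branched chloride at room temperature) and ring closure faster than elimination (secured by the intramolecular five-membered transition state, DBU being added only after chloride is consumed).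

Step 8
Reactants: 16 O-benzyl ether of the target
Product: 17 target, (3S,4S)-4-(3,4-dimethoxybenzyl)-3-{4-[5-{[(3S,4S)-4-(3,4-dimethoxybenzyl)-2-oxotetrahydrofuran-3-yl]methyl}-2-hydroxy-3-methoxyphenoxy]-3-methoxybenzyl}dihydrofuran-2(3H)-one
Conditions: H2 (1 atm), Pd/C, EtOAc/EtOH, rt
Reagents that add atoms: none
Why: Hydrogenolysis of the benzyl aryl ether should free the phenol without affecting the diaryl ether, the methyl ethers or the lactones, no alkene or halide being left at this stage.

Compound list
1 | 3,4-dimethoxybenzyl chloride | COc1ccc(CCl)cc1OC | starting material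
2 | (E)-1,4-dichlorobut-2-ene | ClC/C=C/CCl | starting material
3 | 3,4-dimethoxybenzylmagnesium chloride | COc1ccc(C[Mg]Cl)cc1OC | intermediate
4 | (S)-4-[2-(chloromethyl)but-3-en-1-yl]-1,2-dimethoxybenzene | COc1ccc(C[C@@H](C=C)CCl)cc1OC | intermediate
5 | vinylboronic acid pinacol ester | C=CB1OC(C)(C)C(C)(C)O1 | starting material
6 | 2-[(1E,3S)-3-(chloromethyl)-4-(3,4-dimethoxyphenyl)but-1-en-1-yl]-4,4,5,5-tetramethyl-1,3,2-dioxaborolane | COc1ccc(C[C@@H](/C=C/B2OC(C)(C)C(C)(C)O2)CCl)cc1OC | intermediate
7 | 5-bromo-2-hydroxy-3-methoxybenzaldehyde | COc1cc(Br)cc(C=O)c1O | starting material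
8 | 2-(benzyloxy)-5-bromo-3-methoxybenzaldehyde | COc1cc(Br)cc(C=O)c1OCc1ccccc1 | intermediate
9 | 2-(benzyloxy)-5-bromo-3-methoxyphenyl formate | COc1cc(Br)cc(OC=O)c1OCc1ccccc1 | intermediate
10 | 2-(benzyloxy)-5-bromo-3-methoxyphenol | COc1cc(Br)cc(O)c1OCc1ccccc1 | intermediate
11 | 4-bromo-1-iodo-2-methoxybenzene | COc1cc(Br)ccc1I | starting material
12 | 2-(benzyloxy)-5-bromo-1-(4-bromo-2-methoxyphenoxy)-3-methoxybenzene | COc1cc(Br)cc(Oc2ccc(Br)cc2OC)c1OCc1ccccc1 | intermediate
13 | bis-(E)-styrene dichloride (full name in step 6; (S) at both chloromethyl-bearing carbons) | COc1ccc(C[C@H](CCl)/C=C/c2ccc(Oc3cc(/C=C/[C@@H](CCl)Cc4ccc(OC)c(OC)c4)cc(OC)c3OCc3ccccc3)c(OC)c2)cc1OC | intermediate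
14 | dipotassium bis-chlorocarboxylate (each alkene of 13 changed to ArCH2–CH(CO2K)–; epimers at the carboxylate-bearing carbons) | COc1ccc(C[C@H](CCl)C(Cc2ccc(Oc3cc(CC([C@@H](CCl)Cc4ccc(OC)c(OC)c4)C([O-])=O)cc(OC)c3OCc3ccccc3)c(OC)c2)C([O-])=O)cc1OC.[K+].[K+] | intermediate
15 | O-benzyl bis-lactone, (4S) in both rings, epimeric at both C-3 | COc1ccc(C[C@@H]2COC(=O)C2Cc2ccc(Oc3cc(CC4C(=O)OC[C@H]4Cc4ccc(OC)c(OC)c4)cc(OC)c3OCc3ccccc3)c(OC)c2)cc1OC | intermediate
16 | O-benzyl ether of the target, (3S,4S) in both lactones | COc1ccc(C[C@@H]2COC(=O)[C@H]2Cc2ccc(Oc3cc(C[C@@H]4C(=O)OC[C@H]4Cc4ccc(OC)c(OC)c4)cc(OC)c3OCc3ccccc3)c(OC)c2)cc1OC | intermediate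
17 | target, CNP0183104.1 (full name in step 8) | COc1ccc(C[C@@H]2COC(=O)[C@H]2Cc2ccc(Oc3cc(C[C@@H]4C(=O)OC[C@H]4Cc4ccc(OC)c(OC)c4)cc(OC)c3O)c(OC)c2)cc1OC | target

Total step count: 8
Longest linear sequence: 6 steps (steps 3, 4, 5, 6, 7 and 8, from 7 to 17)

Steps most likely to fail

Step 7: the radical addition may be slow at the hindered, electron-rich alkene carbon. The excited photocatalyst may instead oxidise the styrene or the arenes. Chloride may be lost by substitution or elimination before the carboxylate is in place. The fallback uses known radical chemistry, sets out from 13 and returns at 16. The two chlorides of 13 would be displaced with CsOAc (NaI cat., DMF, 80 °C) to give the bis-acetate F1. Methanolysis (K2CO3, MeOH) would give the diol F2. PhSeC(O)Cl and pyridine in CH2Cl2 would convert it into the bis(Se-phenyl selenocarbonate) F3. Bu3SnH/AIBN (benzene, 80 °C, slow addition) would then generate the two alkoxycarbonyl radicals, which close 5-exo-trig onto the styrene carbons. The benzylic radicals are reduced by the stannane to give the epimeric bis-lactone 15, and DBU equilibration as in step 7 leads to 16.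

Step 1: the benzylic Grignard reagent may give poor enantioface discrimination or direct SN2 substitution instead of SN2', and Wurtz coupling may erode its formation. The fallback uses auxiliary control, sets out from 1 and returns at 4. (S)-4-Benzyloxazolidin-2-one would be N-acylated with but-3-enoyl chloride (n-BuLi, THF, −78 °C) to give the imide F4. Its sodium dienolate (NaHMDS, THF, −78 °C) would be alkylated at the α-carbon with 1 (activated in situ with NaI) on the face opposite the auxiliary benzyl group to give the (S)-configured imide F5. LiBH4 (MeOH, Et2O, 0 °C) would release the alcohol F6 and the auxiliary. An Appel reaction (PPh3, CCl4, CH2Cl2) would give 4.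

Step 5: the C–O coupling between two ortho-substituted partners may be slow, and copper may insert into the C–Br bonds, giving oligomeric ethers or hydrodehalogenation. The fallback sets out from 10 and returns at 12. An oxidative Chan–Lam coupling of 10 with commercial (4-bromo-2-methoxyphenyl)boronic acid (Cu(OAc)2, pyridine, 4 Å molecular sieves, air, CH2Cl2, rt) leaves both C–Br bonds untouched and would give 12 directly. No new compound is made on the way.

Further compounds
F1 | step 7 | bis-acetate of 13 (both CH2Cl changed to CH2OAc) | COc1ccc(C[C@H](COC(C)=O)/C=C/c2ccc(Oc3cc(/C=C/[C@@H](COC(C)=O)Cc4ccc(OC)c(OC)c4)cc(OC)c3OCc3ccccc3)c(OC)c2)cc1OC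
F2 | step 7 | diol from 13 (both CH2Cl changed to CH2OH) | COc1ccc(C[C@H](CO)/C=C/c2ccc(Oc3cc(/C=C/[C@@H](CO)Cc4ccc(OC)c(OC)c4)cc(OC)c3OCc3ccccc3)c(OC)c2)cc1OC
F3 | step 7 | bis(Se-phenyl selenocarbonate) of F2 | COc1ccc(C[C@H](COC(=O)[Se]c5ccccc5)/C=C/c2ccc(Oc3cc(/C=C/[C@@H](COC(=O)[Se]c5ccccc5)Cc4ccc(OC)c(OC)c4)cc(OC)c3OCc3ccccc3)c(OC)c2)cc1OC
F4 | step 1 | (S)-4-benzyl-3-(but-3-enoyl)oxazolidin-2-one | C=CCC(=O)N1[C@@H](Cc2ccccc2)COC1=O
F5 | step 1 | (S)-4-benzyl-3-[(S)-2-(3,4-dimethoxybenzyl)but-3-enoyl]oxazolidin-2-one | COc1ccc(C[C@@H](C=C)C(=O)N2[C@@H](Cc3ccccc3)COC2=O)cc1OC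
F6 | step 1 | (S)-2-(3,4-dimethoxybenzyl)but-3-en-1-ol | COc1ccc(C[C@@H](C=C)CO)cc1OC
F0 | step 5 | none | none
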